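**Retrosynthetic overview**

- Feature: in the cyclohexene (C1 quaternary with methyl and styryl, C2, C3, C4 methyl-bearing sp2 carbon, C5, C6 = CH–indol-5-yl) the aryl sits on C6 beside C5, and C5 is bonded to the methyl-bearing C4. This is the pattern of an aryl added β to an ester whose α-carbon (C5) has captured a methyl ketone (C4), the ester carbon then being lost as CO2.
- C4=C5 comes from a cis-fused β-lactone (–CO2) made from β-hydroxy ester 21. Compound 21 comes from keto-enoate 20 and boronic acid 9 by rhodium-catalysed conjugate arylation (C6–aryl) with aldol closure (C4–C5).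
- 20 comes from keto aldehyde 16 by aryl addition and dehydration (styryl arm). 16 comes from ozonolysis of enoate 14, and 14 from the Diels–Alder adduct (S)-12 of methacrolein and isoprene, which sets C1.
- 9 (used twice) comes from 5-bromoindole-3-acetonitrile by N-tosylation, double methylation, nitrile reduction, methylenation and borylation.
- Ring order: indoles are bought; a temporary cyclohexene is made (step 7) and opened (step 9); the cyclohexane of the target closes in step 12; the β-lactone closes in step 14 and is lost in step 15.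

Key step: step 12

Assumption: the (S)-diphenylprolinol-derived oxazaborolidinium catalyst is taken to give (S)-12, as its formyl C–H···O binding model for 2-substituted acroleins predicts; if the sense proves opposite, the mirror-image catalyst is used and nothing else changes.

Ar = 3-(2-methylbut-3-en-2-yl)-1-tosyl-1H-indol-5-yl (tosyl = 4-methylbenzenesulfonyl).

**Route**

Step 1
Reactants: 1 2-(5-bromo-1H-indol-3-yl)acetonitrile
Product: 2 2-(5-bromo-1-tosyl-1H-indol-3-yl)acetonitrile
Conditions: NaH (1.1 equiv), THF, 0 °C; TsCl (1.1 equiv), 0 °C → rt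
Reagents that add atoms: p-toluenesulfonyl chloride, Cc1ccc(cc1)S(Cl)(=O)=O
Why: N-sulfonylation of the indolide anion, the N–H being the most acidic site, which protects the indole nitrogen through the later base, hydride, rhodium and acylation steps.

Step 2
Reactants: 2 2-(5-bromo-1-tosyl-1H-indol-3-yl)acetonitrile
Product: 4 2-(5-bromo-1-tosyl-1H-indol-3-yl)-2-methylpropanenitrile, via monomethyl nitrile 3 (not isolated)
Conditions: LiHMDS (1.1 equiv), THF, −78 °C; MeI (1.5 equiv), → 0 °C; then LiHMDS (1.2 equiv), −78 °C; MeI (2 equiv), → rt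
Reagents that add atoms: iodomethane, CI
Why: Twofold α-alkylation of an arylacetonitrile anion with the most reactive alkyl halide, which builds the gem-dimethyl carbon of the reverse-prenyl group; the amide base does not metallate C2 of the sulfonylindole in the presence of the far more acidic nitrile α-hydrogen.

Step 3
Reactants: 4 2-(5-bromo-1-tosyl-1H-indol-3-yl)-2-methylpropanenitrile
Product: 6 2-(5-bromo-1-tosyl-1H-indol-3-yl)-2-methylpropanal, via N-aluminated aldimine 5 (not isolated)
Conditions: DIBAL-H (1.5 equiv), toluene/CH2Cl2, −78 → −20 °C; then 1 M HCl, 0 °C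
Reagents that add atoms: water, O
Why: Partial reduction of a nitrile by hydroalumination; the N-aluminated imine resists a second hydride and is hydrolysed to the aldehyde on acidic work-up, and the aryl bromide and sulfonamide are inert to DIBAL-H at low temperature.

Step 4
Reactants: 6 2-(5-bromo-1-tosyl-1H-indol-3-yl)-2-methylpropanal
Product: 7 5-bromo-3-(2-methylbut-3-en-2-yl)-1-tosyl-1H-indole
Conditions: Ph3PCH3Br (1.5 equiv), KHMDS (1.4 equiv), THF, 0 °C; then 6, 0 °C → rt
Reagents that add atoms: methyltriphenylphosphonium bromide, C[P+](c1ccccc1)(c1ccccc1)c1ccccc1.[Br-]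
Why: Wittig methylenation of a non-enolisable α-quaternary aldehyde with the unhindered methylene ylide gives the 1,1-dimethylallyl (reverse-prenyl) group.

Step 5
Reactants: 7 5-bromo-3-(2-methylbut-3-en-2-yl)-1-tosyl-1H-indole
Product: 8 3-(2-methylbut-3-en-2-yl)-5-(4,4,5,5-tetramethyl-1,3,2-dioxaborolan-2-yl)-1-tosyl-1H-indole
Conditions: B2pin2 (1.2 equiv), PdCl2(dppf) (3 mol%), KOAc (3 equiv), dioxane, 85 °C
Reagents that add atoms: bis(pinacolato)diboron, CC1(C)OB(OC1(C)C)B1OC(C)(C)C(C)(C)O1
Why: Miyaura borylation of the aryl bromide; transmetallation with the diboron is faster than Heck insertion of the hindered vinyl group, and the weak acetate base leaves the sulfonamide intact.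

Step 6
Reactants: 8 3-(2-methylbut-3-en-2-yl)-5-(4,4,5,5-tetramethyl-1,3,2-dioxaborolan-2-yl)-1-tosyl-1H-indole
Product: 9 [3-(2-methylbut-3-en-2-yl)-1-tosyl-1H-indol-5-yl]boronic acid
Conditions: NaIO4 (3 equiv), NH4OAc (3 equiv), acetone/H2O (1:1), rt
Reagents that add atoms: water, O
Why: Oxidative deprotection of a pinacol boronate: periodate cleaves the pinacol released in the hydrolysis equilibrium and so drives the ester to the free boronic acid, while without an osmium or ruthenium co-oxidant it does not touch the alkene.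

Step 7
Reactants: 10 methacrolein (2-methylprop-2-enal), 11 isoprene (2-methylbuta-1,3-diene)
Product: 12 (1S)-1,4-dimethylcyclohex-3-ene-1-carbaldehyde
Conditions: (S)-B-(o-tolyl)-diphenylprolinol oxazaborolidine protonated with HN(SO2CF3)2 (10 mol%), isoprene (3 equiv), CH2Cl2, −78 → −40 °C
Reagents that add atoms: none
Why: Catalytic asymmetric Diels–Alder reaction: the cationic boron Lewis acid binds the s-trans enal through boron and a formyl C–H···O contact, a phenyl group covers one face, and isoprene adds to the open face with its methyl para to the formyl-bearing carbon, which sets the quaternary centre (the later C1) as S.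

Step 8
Reactants: 12 (1S)-1,4-dimethylcyclohex-3-ene-1-carbaldehyde, 13 methyl (triphenylphosphoranylidene)acetate
Product: 14 methyl (2E)-3-[(1S)-1,4-dimethylcyclohex-3-en-1-yl]prop-2-enoate
Conditions: 13 (1.5 equiv), toluene, 90 °C
Reagents that add atoms: none
Why: Wittig olefination with a stabilised ylide, which reacts with the non-enolisable neopentyl-type aldehyde on heating and gives the E-enoate; the quaternary centre is not touched.

Step 9
Reactants: 14 methyl (2E)-3-[(1S)-1,4-dimethylcyclohex-3-en-1-yl]prop-2-enoate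
Product: 16 methyl (2E,4S)-4-methyl-7-oxo-4-(2-oxoethyl)oct-2-enoate, via secondary ozonide 15 (not isolated)
Conditions: O3 (1 equiv, Sudan Red 7B end point), CH2Cl2, −78 °C; then Me2S, −78 °C → rt
Reagents that add atoms: ozone, [O-][O+]=O
Why: Ozonolysis (Criegee sequence, reductive work-up): electrophilic ozone attacks the electron-rich trisubstituted ring alkene far faster than the ester-conjugated alkene, so the ring alone is cleaved, its CH= carbon becoming the aldehyde of the two-carbon arm and its methyl-bearing carbon the methyl ketone of the 3-oxobutyl arm.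

Step 10
Reactants: 16 methyl (2E,4S)-4-methyl-7-oxo-4-(2-oxoethyl)oct-2-enoate, 9 [3-(2-methylbut-3-en-2-yl)-1-tosyl-1H-indol-5-yl]boronic acid
Product: 18 methyl (2E,4S)-4-(2-Ar-2-hydroxyethyl)-4-methyl-7-oxooct-2-enoate (both carbinol epimers), via arylethylzinc 17 (not isolated)
Conditions: 9 (2.0 equiv), Et2Zn (6.0 equiv), toluene, 60 °C; then 16, Me2NCH2CH2OH (10 mol%), toluene, −10 → 10 °C; aq NH4Cl
Reagents that add atoms: none
Why: Boron-to-zinc exchange followed by amino-alcohol-promoted aryl transfer from zinc to an aldehyde; arylzincs add to aldehydes but neither to the methyl ketone nor to the enoate, and the uncontrolled carbinol centre is removed in step 11.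

Step 11
Reactants: 18 methyl (2E,4S)-4-(2-Ar-2-hydroxyethyl)-4-methyl-7-oxooct-2-enoate
Product: 20 methyl (2E,4S)-4-[(E)-2-Ar-ethenyl]-4-methyl-7-oxooct-2-enoate, via sulfamate ester 19 (not isolated)
Conditions: methyl N-(triethylammoniosulfonyl)carbamate (Burgess reagent, 2 equiv), toluene, rt → 70 °C
Reagents that add atoms: none
Why: Burgess dehydration (syn elimination through the sulfamate ester): the only β-hydrogens are on the CH2 beside the quaternary carbon, so the alkene can form in one position only, conjugated with the indole, as the less strained E isomer; ketone and enoate are inert.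

Step 12
Reactants: 20 methyl (2E,4S)-4-[(E)-2-Ar-ethenyl]-4-methyl-7-oxooct-2-enoate, 9 [3-(2-methylbut-3-en-2-yl)-1-tosyl-1H-indol-5-yl]boronic acid
Product: 21 methyl (1R,2S,5S,6R)-6-Ar-5-[(E)-2-Ar-ethenyl]-2-hydroxy-2,5-dimethylcyclohexane-1-carboxylate
Conditions: Rh(acac)(C2H4)2 (5 mol%), (R)-BINAP (7.5 mol%), 9 (2.5 equiv), H2O (5 equiv), dioxane, 90 °C
Reagents that add atoms: none
Why: Proposed new method: transmetallation of 9 to the hydroxo complex of monovalent rhodium gives an aryl–rhodium that inserts the enoate C=C with aryl going to the β-carbon (C6–aryl bond), and the resulting oxa-π-allyl rhodium enolate adds to the tethered methyl ketone (C4–C5 bond) before water protonates it, hydrolysis of the rhodium alkoxide then returning Rh–OH; the closest known reactions are the rhodium–BINAP conjugate addition–aldol cyclisation of arylboronic acids with enone–ketones and the Hayashi–Miyaura arylation of β-substituted enoates, combined here on an enoate whose β-carbon lies next to a quaternary carbon. The single ring (cyclohexane C1–C6) closes in a 6-(enolexo)-exo-trig aldol through a chair Zimmerman–Traxler transition state in which rhodium bridges the enolate and ketone oxygens. C6 is set in the insertion by the ligand: by the established model for (E)-enoates, (R)-BINAP delivers aryl to the re face of the α-carbon, which places the aryl trans to the styryl group on C1, and since methyl, styryl and the oxobutyl chain on C1 are of similar size the substrate bias is small and the ligand decides. C5 follows from the enolate rotamer of least allylic strain (C6–H in the enolate plane), which puts the ester trans to the aryl, and C4 from the chair with the ketone methyl equatorial and its oxygen held by rhodium, which puts the hydroxyl cis to the ester. The step needs chemoselectivity for the enoate over the styryl and vinyl alkenes and the ketone, secured because only the ester-conjugated alkene is polarised enough for aryl–rhodium insertion, and it needs ring closure to outrun protonation, favoured by the intramolecular six-ring aldol and the small amount of water.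

Step 13
Reactants: 21 methyl (1R,2S,5S,6R)-6-Ar-5-[(E)-2-Ar-ethenyl]-2-hydroxy-2,5-dimethylcyclohexane-1-carboxylate
Product: 23 (1R,2S,5S,6R)-6-Ar-5-[(E)-2-Ar-ethenyl]-2-hydroxy-2,5-dimethylcyclohexane-1-carboxylic acid, via trimethylstannyl ester 22 (not isolated)
Conditions: Me3SnOH (8 equiv), 1,2-dichloroethane, 80 °C; then 5% aq HCl
Reagents that add atoms: trimethyltin hydroxide, C[Sn](C)(C)O
Why: Methyl ester cleavage with trimethyltin hydroxide (acyl substitution under neutral conditions): no free alkoxide is formed, so the tertiary aldol is not opened by retro-aldol reaction and the sulfonamides and stereocentres stay intact.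

Step 14
Reactants: 23 (1R,2S,5S,6R)-6-Ar-5-[(E)-2-Ar-ethenyl]-2-hydroxy-2,5-dimethylcyclohexane-1-carboxylic acid
Product: 25 cis-fused β-lactone of 23 (7-oxabicyclo[4.2.0]octan-8-one; lactone oxygen on the methyl-bearing C4 and carbonyl on C5; configurations of 23 retained), via mixed sulfonic anhydride 24 (not isolated)
Conditions: TsCl (2 equiv), pyridine, 0 → 4 °C
Reagents that add atoms: none
Why: β-Lactonisation by carboxyl activation: the acid forms the mixed carboxylic–sulfonic anhydride, which acylates the cis tertiary hydroxyl with retention at C4 and C5 and gives the cis-fused four-membered lactone.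

Step 15
Reactants: 25 cis-fused β-lactone of 23
Product: 26 5-{(E)-2-[(1S,2R)-2-Ar-1,4-dimethylcyclohex-3-en-1-yl]ethenyl}-3-(2-methylbut-3-en-2-yl)-1-tosyl-1H-indole
Conditions: toluene, 110 °C
Reagents that add atoms: none
Why: Thermal decarboxylation of a β-lactone (stereospecific [2+2] cycloreversion): CO2 leaves and the alkene can only appear between C4 and C5, which erases these two stereocentres and fixes the double bond beside C6; refluxing toluene is kept well below the range in which the styryl/ring-alkene 1,5-diene could undergo Cope rearrangement.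

Step 16
Reactants: 26 5-{(E)-2-[(1S,2R)-2-Ar-1,4-dimethylcyclohex-3-en-1-yl]ethenyl}-3-(2-methylbut-3-en-2-yl)-1-tosyl-1H-indole
Product: 27 5-[(E)-2-{(1S,2R)-1,4-dimethyl-2-[3-(2-methylbut-3-en-2-yl)-1H-indol-5-yl]cyclohex-3-en-1-yl}ethenyl]-3-(2-methylbut-3-en-2-yl)-1H-indole (EANPDB:ANNO_00013)
Conditions: KOH (10 equiv), EtOH/THF/H2O, 70 °C
Reagents that add atoms: none
Why: Nucleophilic N-desulfonylation: hydroxide attacks sulfur and the indolide leaves, which removes both tosyl groups without touching the alkenes or the two stereocentres of the cyclohexene.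

**Compound list**

1 | 2-(5-bromo-1H-indol-3-yl)acetonitrile | N#CCc1c[nH]c2ccc(Br)cc12 | starting material
2 | 2-(5-bromo-1-tosyl-1H-indol-3-yl)acetonitrile | N#CCc1cn(S(=O)(=O)c3ccc(C)cc3)c2ccc(Br)cc12 | intermediate
3 | 2-(5-bromo-1-tosyl-1H-indol-3-yl)propanenitrile (racemic; not isolated) | N#CC(C)c1cn(S(=O)(=O)c3ccc(C)cc3)c2ccc(Br)cc12 | intermediate
4 | 2-(5-bromo-1-tosyl-1H-indol-3-yl)-2-methylpropanenitrile | N#CC(C)(C)c1cn(S(=O)(=O)c3ccc(C)cc3)c2ccc(Br)cc12 | intermediate
5 | N-(diisobutylaluminio) aldimine of 6 (not isolated) | CC(C)C[Al](CC(C)C)N=CC(C)(C)c1cn(S(=O)(=O)c3ccc(C)cc3)c2ccc(Br)cc12 | intermediate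
6 | 2-(5-bromo-1-tosyl-1H-indol-3-yl)-2-methylpropanal | O=CC(C)(C)c1cn(S(=O)(=O)c3ccc(C)cc3)c2ccc(Br)cc12 | intermediate
7 | 5-bromo-3-(2-methylbut-3-en-2-yl)-1-tosyl-1H-indole | C=CC(C)(C)c1cn(S(=O)(=O)c3ccc(C)cc3)c2ccc(Br)cc12 | intermediate
8 | 3-(2-methylbut-3-en-2-yl)-5-(4,4,5,5-tetramethyl-1,3,2-dioxaborolan-2-yl)-1-tosyl-1H-indole | C=CC(C)(C)c1cn(S(=O)(=O)c3ccc(C)cc3)c2ccc(B4OC(C)(C)C(C)(C)O4)cc12 | intermediate
9 | [3-(2-methylbut-3-en-2-yl)-1-tosyl-1H-indol-5-yl]boronic acid | C=CC(C)(C)c1cn(S(=O)(=O)c3ccc(C)cc3)c2ccc(B(O)O)cc12 | intermediate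
10 | methacrolein | C=C(C)C=O | starting material
11 | isoprene | C=CC(C)=C | starting material
12 | (1S)-1,4-dimethylcyclohex-3-ene-1-carbaldehyde | O=C[C@]1(C)CC=C(C)CC1 | intermediate
13 | methyl (triphenylphosphoranylidene)acetate | COC(=O)C=P(c1ccccc1)(c1ccccc1)c1ccccc1 | starting material
14 | methyl (2E)-3-[(1S)-1,4-dimethylcyclohex-3-en-1-yl]prop-2-enoate | COC(=O)/C=C/[C@]1(C)CC=C(C)CC1 | intermediate
15 | secondary ozonide (1,2,4-trioxolane) of 14 (not isolated; trioxolane carbons unassigned) | COC(=O)/C=C/[C@]1(C)CC2OOC(C)(O2)CC1 | intermediate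
16 | methyl (2E,4S)-4-methyl-7-oxo-4-(2-oxoethyl)oct-2-enoate | O=CC[C@](/C=C/C(=O)OC)(C)CCC(C)=O | intermediate
17 | ethyl[3-(2-methylbut-3-en-2-yl)-1-tosylindol-5-yl]zinc (not isolated) | CC[Zn]c1ccc2c(c1)c(C(C)(C)C=C)cn2S(=O)(=O)c1ccc(C)cc1 | intermediate
18 | methyl (2E,4S)-4-(2-Ar-2-hydroxyethyl)-4-methyl-7-oxooct-2-enoate (carbinol epimers) | C=CC(C)(C)c1cn(S(=O)(=O)c5ccc(C)cc5)c2ccc(C(O)C[C@](/C=C/C(=O)OC)(C)CCC(C)=O)cc12 | intermediate
19 | triethylammonium N-(methoxycarbonyl)sulfamate ester of 18 (not isolated) | C=CC(C)(C)c1cn(S(=O)(=O)c5ccc(C)cc5)c2ccc(C(OS(=O)(=O)[N-]C(=O)OC)C[C@](/C=C/C(=O)OC)(C)CCC(C)=O)cc12.CC[NH+](CC)CC | intermediate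
20 | methyl (2E,4S)-4-[(E)-2-Ar-ethenyl]-4-methyl-7-oxooct-2-enoate | C=CC(C)(C)c1cn(S(=O)(=O)c5ccc(C)cc5)c2ccc(/C=C/[C@](/C=C/C(=O)OC)(C)CCC(C)=O)cc12 | intermediate
21 | methyl (1R,2S,5S,6R)-6-Ar-5-[(E)-2-Ar-ethenyl]-2-hydroxy-2,5-dimethylcyclohexane-1-carboxylate (hydroxyl cis to ester, ester trans to aryl, aryl trans to styryl) | C=CC(C)(C)c1cn(S(=O)(=O)c5ccc(C)cc5)c2ccc(/C=C/[C@]3(C)CC[C@](C)(O)[C@H](C(=O)OC)[C@H]3c7ccc8n(S(=O)(=O)c6ccc(C)cc6)cc(C(C)(C)C=C)c8c7)cc12 | intermediate
22 | trimethylstannyl ester of 23 (not isolated) | C=CC(C)(C)c1cn(S(=O)(=O)c5ccc(C)cc5)c2ccc(/C=C/[C@]3(C)CC[C@](C)(O)[C@H](C(=O)O[Sn](C)(C)C)[C@H]3c7ccc8n(S(=O)(=O)c6ccc(C)cc6)cc(C(C)(C)C=C)c8c7)cc12 | intermediate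
23 | (1R,2S,5S,6R)-6-Ar-5-[(E)-2-Ar-ethenyl]-2-hydroxy-2,5-dimethylcyclohexane-1-carboxylic acid | C=CC(C)(C)c1cn(S(=O)(=O)c5ccc(C)cc5)c2ccc(/C=C/[C@]3(C)CC[C@](C)(O)[C@H](C(=O)O)[C@H]3c7ccc8n(S(=O)(=O)c6ccc(C)cc6)cc(C(C)(C)C=C)c8c7)cc12 | intermediate
24 | mixed carboxylic–p-toluenesulfonic anhydride of 23 (not isolated) | C=CC(C)(C)c1cn(S(=O)(=O)c5ccc(C)cc5)c2ccc(/C=C/[C@]3(C)CC[C@](C)(O)[C@H](C(=O)OS(=O)(=O)c9ccc(C)cc9)[C@H]3c7ccc8n(S(=O)(=O)c6ccc(C)cc6)cc(C(C)(C)C=C)c8c7)cc12 | intermediate
25 | cis-fused β-lactone of 23 (7-oxabicyclo[4.2.0]octan-8-one; configurations of 23 retained) | C=CC(C)(C)c1cn(S(=O)(=O)c5ccc(C)cc5)c2ccc(/C=C/[C@]3(C)CC[C@](C)(O4)[C@H](C4=O)[C@H]3c7ccc8n(S(=O)(=O)c6ccc(C)cc6)cc(C(C)(C)C=C)c8c7)cc12 | intermediate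
26 | 5-{(E)-2-[(1S,2R)-2-Ar-1,4-dimethylcyclohex-3-en-1-yl]ethenyl}-3-(2-methylbut-3-en-2-yl)-1-tosyl-1H-indole | C=CC(C)(C)c1cn(S(=O)(=O)c5ccc(C)cc5)c2ccc(/C=C/[C@]3(C)CCC(C)=C[C@H]3c7ccc8n(S(=O)(=O)c6ccc(C)cc6)cc(C(C)(C)C=C)c8c7)cc12 | intermediate
27 | 5-[(E)-2-{(1S,2R)-1,4-dimethyl-2-[3-(2-methylbut-3-en-2-yl)-1H-indol-5-yl]cyclohex-3-en-1-yl}ethenyl]-3-(2-methylbut-3-en-2-yl)-1H-indole | C=CC(C)(C)c1c[nH]c2ccc(/C=C/[C@]3(C)CCC(C)=C[C@H]3c3ccc4[nH]cc(C(C)(C)C=C)c4c3)cc12 | target

**Totals**

Total step count: 16. Longest linear sequence: 13 steps (steps 1–6, then 10–16).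

**Steps most likely to fail**

Step 12 (the step with the proposed new method). Protonation of the ester-derived rhodium enolate by water may outrun ring closure, or the aldol may give a hydroxy ester that cannot lactonise, so that the open-chain conjugate adduct or an unusable ring product accumulates. The fallback sets out from 20 and 9 and uses known reactions only. Hayashi–Miyaura arylation of 20 with 9 under protic conditions (Rh(acac)(C2H4)2, (R)-BINAP, dioxane/H2O 10:1, 100 °C) is run deliberately to the open-chain product, methyl (3R,4S)-3-Ar-4-[(E)-2-Ar-ethenyl]-4-methyl-7-oxooctanoate F1, with C6 still set by the ligand. Excess DIBAL-H (CH2Cl2, −78 → 0 °C) reduces ester and ketone to the diol F2, and Dess–Martin periodinane returns the ketone and gives the aldehyde, keto aldehyde F3. Piperidinium acetate (benzene, rt → 50 °C) forms the aldehyde enamine, which attacks the ketone in a six-ring aldol condensation to the conjugated enal, 2,5-dimethyl-6-Ar-5-[(E)-2-Ar-ethenyl]cyclohex-1-ene-1-carbaldehyde F4, whose double bond lies regiospecifically between C4 and C5. Tsuji–Wilkinson decarbonylation with stoichiometric RhCl(PPh3)3 (toluene, 110 °C) removes the formyl group, and the sequence comes back to the route at 26.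

Step 10. Boron-to-zinc exchange may be incomplete, the mixed zinc reagent may transfer ethyl instead of aryl, or the Lewis-acidic zinc species may trigger aldol cyclisation of the 1,6-keto aldehyde. The fallback sets out from bromide 7 and aldehyde 16 and changes the organometal. An aromatic Finkelstein exchange (copper iodide CuI, NaI, trans-N,N′-dimethylcyclohexane-1,2-diamine, dioxane, 110 °C) converts 7 into 5-iodo-3-(2-methylbut-3-en-2-yl)-1-tosyl-1H-indole F5. A Nozaki–Hiyama–Kishi coupling of F5 with 16 (CrCl2, NiCl2 as catalyst, DMF, rt) then gives the arylchromium adduct of the aldehyde alone, since organochromium reagents ignore ketones and esters, and the sequence comes back to the route at 18.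

Step 13. Acyl substitution at the ester, which is flanked by the tertiary carbinol and the aryl-bearing carbon, may be too slow, and forcing it may open the aldol by retro-aldol cleavage. The fallback sets out from 21 and avoids attack of an oxygen nucleophile at the hindered carbonyl. DIBAL-H (CH2Cl2, −78 → 0 °C) reduces the ester to the 1,3-diol F6 (CO2Me of 21 replaced by CH2OH). TEMPO with PhI(OAc)2 oxidises only the primary alcohol to the β-hydroxy aldehyde F7 (CO2Me of 21 replaced by CHO). Pinnick oxidation (NaClO2, NaH2PO4, 2-methylbut-2-ene, t-BuOH/H2O) gives the acid, and the sequence comes back to the route at 23.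

**Further compounds**

F1 | step 12 | methyl (3R,4S)-3-Ar-4-[(E)-2-Ar-ethenyl]-4-methyl-7-oxooctanoate | C=CC(C)(C)c1cn(S(=O)(=O)c5ccc(C)cc5)c2ccc(/C=C/[C@](C)(CCC(C)=O)[C@@H](CC(=O)OC)c7ccc8n(S(=O)(=O)c6ccc(C)cc6)cc(C(C)(C)C=C)c8c7)cc12
F2 | step 12 | (3R,4S)-3-Ar-4-[(E)-2-Ar-ethenyl]-4-methyloctane-1,7-diol (C7 epimers) | C=CC(C)(C)c1cn(S(=O)(=O)c5ccc(C)cc5)c2ccc(/C=C/[C@](C)(CCC(C)O)[C@@H](CCO)c7ccc8n(S(=O)(=O)c6ccc(C)cc6)cc(C(C)(C)C=C)c8c7)cc12
F3 | step 12 | (3R,4S)-3-Ar-4-[(E)-2-Ar-ethenyl]-4-methyl-7-oxooctanal | C=CC(C)(C)c1cn(S(=O)(=O)c5ccc(C)cc5)c2ccc(/C=C/[C@](C)(CCC(C)=O)[C@@H](CC=O)c7ccc8n(S(=O)(=O)c6ccc(C)cc6)cc(C(C)(C)C=C)c8c7)cc12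
F4 | step 12 | 2,5-dimethyl-6-Ar-5-[(E)-2-Ar-ethenyl]cyclohex-1-ene-1-carbaldehyde (ring stereocentres as in 26) | C=CC(C)(C)c1cn(S(=O)(=O)c5ccc(C)cc5)c2ccc(/C=C/[C@]3(C)CCC(C)=C(C=O)[C@H]3c7ccc8n(S(=O)(=O)c6ccc(C)cc6)cc(C(C)(C)C=C)c8c7)cc12
F5 | step 10 | 5-iodo-3-(2-methylbut-3-en-2-yl)-1-tosyl-1H-indole | C=CC(C)(C)c1cn(S(=O)(=O)c3ccc(C)cc3)c2ccc(I)cc12
F6 | step 13 | 1,3-diol from 21 (CO2Me replaced by CH2OH, configurations as in 21) | C=CC(C)(C)c1cn(S(=O)(=O)c5ccc(C)cc5)c2ccc(/C=C/[C@]3(C)CC[C@](C)(O)[C@H](CO)[C@H]3c7ccc8n(S(=O)(=O)c6ccc(C)cc6)cc(C(C)(C)C=C)c8c7)cc12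
F7 | step 13 | β-hydroxy aldehyde from 21 (CO2Me replaced by CHO, configurations as in 21) | C=CC(C)(C)c1cn(S(=O)(=O)c5ccc(C)cc5)c2ccc(/C=C/[C@]3(C)CC[C@](C)(O)[C@H](C=O)[C@H]3c7ccc8n(S(=O)(=O)c6ccc(C)cc6)cc(C(C)(C)C=C)c8c7)cc12
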